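## Analysis of the target

The target 26 is a non-symmetric diaryl ether made of two benzoic acids. Ring A carries CO2H at C1, the ether oxygen at C2, a free OH at C3, Cl at C4, OCH3 at C5 and H at C6. Ring B carries CO2H at C1', the ether oxygen at C2', H at C3', CH3 at C4', H at C5' and OH at C6'. There are no stereocenters, and three ortho substituents of modest size around the C2–O–C2' bridge should not give a configurationally stable axis. The main difficulty is the ether bond: its oxygen is flanked by CO2H and OH on ring A and by CO2H on ring B, so a late C–O coupling would join two hindered partners. Ring A adds a second problem, a contiguous and fully differentiated C1–C5 pattern with chlorine between two oxygens, of which only the C5 oxygen stays methylated. Sensitive points are the ring B acid (a 2,6-dioxygenated benzoic acid, prone to decarboxylation in hot acid), the aryl chloride (excludes routine hydrogenolysis) and the C3–OH, which can lactonise onto the C1' carboxyl to a depsidone. The strategy rests on ring B: the sequence C1'(CO2H)–C6'(OH)–C5'(H)–C4'(CH3) is the C3–C6 diene of a 4-oxygenated 6-methyl-2-pyrone-3-carboxylate, and the missing C2' and C3' are the two carbons of an alkyne already bonded through oxygen to ring A.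

## Retrosynthetic reasoning

**Endgame adjustments (26 back to 22).** No skeletal bond is cut here. The ring B ester of 25 is hydrolysed last. Before that, one Lewis-acid dealkylation of 24 removes the C3 benzyl ether and the C6' methyl ether together; the C6' ether is singled out by chelation to the neighbouring ester, while the C5 methyl ether has no such neighbour. The ring A carboxyl of 24 goes back through aldehyde 23 to dioxolane 22. The acetal is needed because an alkyllithium is used earlier, and the benzyl ether is kept through the aldehyde oxidation so that no free phenol meets its chlorinating by-product.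

**Ring B (22 to 15 and 20).** The C1'–C2' and C3'–C4' bonds are cut, which takes ring B apart into the ynol ether 15 and the pyrone 20. This avoids the hindered C2–O–C2' bond: that oxygen is attached to ring A as a simple phenol ether and ring B is built around it. The forward reaction must join the alkyne terminus to pyrone C6 and the oxygen-bearing carbon to C3, and the bridged lactone 21 must then aromatise by decarboxylative cycloreversion. Carboxyl, oxygen and methyl of ring B then arrive in their final positions, with no later oxidation or elimination.

**Ynol ether (15 to 8 and 9).** The O–C(sp) bond is cut. Phenol 8 is vinylated with trichloroethylene 9 (through dichloroacetylene 10) to the dichlorovinyl ether 11. The aldehyde is acetalised only then (12), which avoids an acid-labile ortho-hydroxybenzaldehyde acetal. Alkyllithium-induced elimination and halogen–lithium exchange (13, 14) then give 15.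

**Ring A pattern (8 to 1).** The formyl group of 8 is cut off next to the free phenol, because magnesium-mediated ortho-formylation of phenol 6 (through 7) can only reach that position. Phenol 6 comes from aldehyde 4 by Baeyer–Villiger oxidation via formate 5, so the carbon that first carried the aldehyde becomes the oxygen of the future ether. Aldehyde 4 is the benzyl ether of 3, and 3 comes from 2 by chelation-controlled demethylation, which differentiates the two oxygens that flank chlorine. Aldehyde 2 is the only possible formylation product of 2-chloro-1,3-dimethoxybenzene 1, which already holds chlorine between two oxygens. Every regiochemical question on ring A is thereby settled by symmetry or by a directing neighbour.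

**Pyrone (20 to 16 and 17).** The pyrone 20 is the O-methyl ether of 19. Pyrone 19 is cut at its C3–C4 bond and at the lactone C–O bond into dimethyl malonate 16 and diketene 17, with the acetoacetylmalonate 18 as the open-chain intermediate.

## Alternatives that were turned down

**Alternative 1:** Ring A is cut at C2–C3 and C1–C6, and ring B with the ether oxygen is held in a benzofuran-3-one whose C2 is ring A C2.
- **Forward key step:** Diels–Alder addition of the chlorinated ketene-acetal diene A3 to the exocyclic alkene of benzofuranone A2 gives, after acidic work-up, the spiro chloro-methoxy-cyclohexenone A1. Dehydrogenation to the dienone and hydroxide attack on the benzofuranone carbonyl would then break the bond to the spiro carbon, releasing the ring B carboxylate and aromatising ring A.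
- **For:** Chlorine, the C5 methoxy group and a free C3–OH come from the diene in defined positions. The ether oxygen is present from the start, and ring A needs no protecting group. On paper the sequence could be shorter than the chosen one, and on protecting-group economy it is stronger.
- **Against:** The chlorinated diene A3 is labile and must add to a trisubstituted, captodative alkene to create a fully substituted spiro carbon. Two stereocenters are made only to be destroyed. The dehydrogenation and the ring cleavage are two further uncertain steps: hydroxide can also attack the ring A ketone or exchange the vinylogous ester.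
- **Comparison:** The risk is spread over three consecutive steps. The chosen route has one risky step, and that step delivers ring B already aromatic.

**Alternative 2:** Ring A is cut at C1–C2 and C4–C5, and the ether oxygen stays on ring B as the aryloxyacetone A5.
- **Forward key step:** The enolate of A5 adds through its aryloxy-bearing carbon to dimethyl fumarate A6, and the methyl ketone closes onto the distal ester to give the dioxocyclohexanecarboxylate A4. Chlorination at C4, dehydrogenation to the resorcinol and mono-methylation at the C5 oxygen would follow.
- **For:** The materials are cheap, no thermally labile alkyne is needed, and chlorine would enter at C4 between the two carbonyls without any regiochemical doubt. On these points it is stronger than the chosen route.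
- **Against:** In A4 and in the open-chain Michael adduct the aryloxy group is β to an ester-stabilised carbanion, so the ring B phenoxide can be lost by E1cB elimination under the alkoxide conditions of the Claisen closure. Enolisation of A5 towards the aryloxy-bearing carbon and not the methyl group is not assured. After ring closure, aromatisation and the choice between the two resorcinol oxygens still have to be solved.
- **Comparison:** The chosen route forms the arene at the correct oxidation level, with all oxygens differentiated beforehand, and never places the ether oxygen β to a carbanion.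

**Alternative 3:** Ring B is cut at C2'–C3' and C6'–C1', so the alkyne carries both the aryloxy group and the ring B ester.
- **Forward key step:** The vinylketene acetal A9 adds across the aryloxy ynoate A8, and the adduct aromatises by loss of methanol and desilylation to the hydroxybenzoate A7.
- **For:** Vinylketene acetal and alkynoate give salicylates in a well-known normal-demand Diels–Alder reaction. A7 has ring A already as an ester and the C6' oxygen free, so the endgame would be about two steps shorter than the chosen one. On the endgame it is stronger.
- **Against:** A8 is a push–pull alkyne, and the aryloxy donor raises its LUMO, so it is a poor dienophile for an electron-rich diene. A nucleophilic diene can add at the aryloxy-bearing carbon and expel the aryloxide, which destroys the future ether bond. Making A8 with the ring A ester in place is not compatible with the alkyllithium route to ynol ethers.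
- **Comparison:** The chosen route uses the same alkyne oxygen but with matched polarity (electron-rich alkyne, electron-poor pyrone), has no leaving-group problem, and both partners come from known procedures. It pays with an acetal detour and one dealkylation more.

Key step: step 11

Remark: the ether axis of 26 is taken not to be configurationally stable, so the target is treated as achiral and no stereocontrol is planned.

## Route

Step 1
Reactants: 1 2-chloro-1,3-dimethoxybenzene
Product: 2 3-chloro-2,4-dimethoxybenzaldehyde
Conditions: Cl2CHOMe, TiCl4, CH2Cl2, −10 → 0 °C; then ice/H2O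
Reagents that add atoms: dichloromethyl methyl ether, COC(Cl)Cl (formyl carbon); water, O (formyl oxygen, on work-up)
Why: Rieche formylation (electrophilic aromatic substitution); the two activated positions of 1, each ortho to one methoxy group and para to the other, are equivalent, so a single aldehyde should form.

Step 2
Reactants: 2 3-chloro-2,4-dimethoxybenzaldehyde
Product: 3 3-chloro-2-hydroxy-4-methoxybenzaldehyde
Conditions: BCl3 (1.2 equiv), CH2Cl2, −78 → 0 °C; then H2O
Reagents that add atoms: none
Why: Chelation-controlled Lewis-acid demethylation; BCl3 bound to the aldehyde oxygen activates only the ortho methyl ether, which is also twisted out of conjugation by its two neighbours, so the para methoxy group should stay.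

Step 3
Reactants: 3 3-chloro-2-hydroxy-4-methoxybenzaldehyde
Product: 4 2-(benzyloxy)-3-chloro-4-methoxybenzaldehyde
Conditions: BnBr, K2CO3, DMF, 50 °C
Reagents that add atoms: benzyl bromide, BrCc1ccccc1
Why: Williamson ether synthesis on the phenoxide; benzyl is chosen because it should survive n-BuLi, heat and the chlorite oxidation and is removed by BCl3 at the end without touching the aryl chloride.

Step 4
Reactants: 4 2-(benzyloxy)-3-chloro-4-methoxybenzaldehyde
Product: 6 2-(benzyloxy)-3-chloro-4-methoxyphenol, via aryl formate 5 (not isolated)
Conditions: mCPBA, CH2Cl2, 0 °C → rt; then K2CO3 (cat.), MeOH, rt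
Reagents that add atoms: 3-chloroperoxybenzoic acid (mCPBA), OOC(=O)c1cccc(Cl)c1
Why: Baeyer–Villiger (Dakin-type) oxidation; the aryl group, made electron-rich by the ortho benzyloxy and para methoxy groups, should migrate in preference to hydrogen, and the formate is methanolysed in the same flask.

Step 5
Reactants: 6 2-(benzyloxy)-3-chloro-4-methoxyphenol
Product: 8 3-(benzyloxy)-4-chloro-2-hydroxy-5-methoxybenzaldehyde, via benzylic alcohol 7 (not isolated)
Conditions: (CH2O)n, MgCl2, Et3N, MeCN, reflux; then 1 M HCl
Reagents that add atoms: paraformaldehyde (as formaldehyde), C=O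
Why: Magnesium-mediated ortho-formylation of a phenol (Casnati–Skattebøl); the magnesium phenoxide delivers formaldehyde to the only free ortho position (the other ortho and the para position are substituted), and the hydroxymethyl intermediate is oxidised in situ by a second equivalent of formaldehyde.

Step 6
Reactants: 8 3-(benzyloxy)-4-chloro-2-hydroxy-5-methoxybenzaldehyde; 9 trichloroethylene
Product: 11 3-(benzyloxy)-4-chloro-2-{[(E)-1,2-dichloroethenyl]oxy}-5-methoxybenzaldehyde, via dichloroacetylene 10 (not isolated)
Conditions: K2CO3, DMF, 70 °C
Reagents that add atoms: none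
Why: Known O-dichlorovinylation of phenols: base converts 9 into dichloroacetylene, the phenoxide adds to it and anti protonation should give the (E)-1,2-dichlorovinyl ether; the aldehyde has no α-hydrogen and should be inert.

Step 7
Reactants: 11 3-(benzyloxy)-4-chloro-2-{[(E)-1,2-dichloroethenyl]oxy}-5-methoxybenzaldehyde
Product: 12 2-[3-(benzyloxy)-4-chloro-2-{[(E)-1,2-dichloroethenyl]oxy}-5-methoxyphenyl]-1,3-dioxolane
Conditions: ethylene glycol, p-toluenesulfonic acid (cat.), benzene, Dean–Stark, reflux
Reagents that add atoms: ethylene glycol, OCCO
Why: Acid-catalysed acetalisation with removal of water; the dichlorovinyl ether is an electron-poor enol ether that should resist protonation, and with the phenol oxygen already capped the acetal has no ortho hydroxyl to make it labile.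

Step 8
Reactants: 12 2-[3-(benzyloxy)-4-chloro-2-{[(E)-1,2-dichloroethenyl]oxy}-5-methoxyphenyl]-1,3-dioxolane
Product: 15 2-[3-(benzyloxy)-4-chloro-2-(ethynyloxy)-5-methoxyphenyl]-1,3-dioxolane, via chloroethynyl ether 13 (not isolated), via lithium acetylide 14 (not isolated)
Conditions: n-BuLi (2.3 equiv), THF, −78 → −40 °C; then H2O, −78 → 0 °C; neutral work-up, used at once
Reagents that add atoms: none
Why: Known conversion of 1,2-dichlorovinyl ethers into ynol ethers: dehydrochlorination gives the chloroalkyne, chlorine–lithium exchange gives the acetylide, and water protonates it. The ring chlorine has no ortho hydrogen (no aryne path) and should not exchange at −78 °C, and the dioxolane is inert to n-BuLi.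

Step 9
Reactants: 16 dimethyl malonate; 17 diketene
Product: 19 methyl 4-hydroxy-6-methyl-2-oxo-2H-pyran-3-carboxylate, via acetoacetylmalonate 18 (not isolated)
Conditions: NaH, THF, 0 °C → reflux; then aq. HCl
Reagents that add atoms: none
Why: C-acylation of the sodium malonate by diketene (attack at the lactone carbonyl) gives the acetoacetylmalonate, whose ketone enol oxygen lactonises onto one ester with loss of methanol; this is the known pyrone synthesis from diketene and active-methylene compounds.

Step 10
Reactants: 19 methyl 4-hydroxy-6-methyl-2-oxo-2H-pyran-3-carboxylate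
Product: 20 methyl 4-methoxy-6-methyl-2-oxo-2H-pyran-3-carboxylate
Conditions: Me2SO4, K2CO3, acetone, reflux
Reagents that add atoms: dimethyl sulfate, COS(=O)(=O)OC
Why: O-alkylation of a vinylogous acid with a hard electrophile; the 4-oxygen is the reactive site of the delocalised anion of 4-hydroxy-2-pyrones, and any 2-methoxy-4-pyranone isomer would be separated.

Step 11
Reactants: 15 2-[3-(benzyloxy)-4-chloro-2-(ethynyloxy)-5-methoxyphenyl]-1,3-dioxolane; 20 methyl 4-methoxy-6-methyl-2-oxo-2H-pyran-3-carboxylate
Product: 22 methyl 2-[2-(benzyloxy)-3-chloro-6-(1,3-dioxolan-2-yl)-4-methoxyphenoxy]-6-methoxy-4-methylbenzoate, via bridged lactone 21 (not isolated)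
Conditions: toluene, 110–130 °C, sealed tube, 20 in 1.5-fold excess, 2,6-di-tert-butyl-4-methylphenol (trace)
Reagents that add atoms: none
Why: The electron-poor diene of 20 (C3=C4–C5=C6, LUMO lowered by the C3 ester and the lactone carbonyl) and the electron-rich alkyne of 15 should combine in an inverse-electron-demand [4+2] cycloaddition; the closest known reaction type is the benzannulation of 2-pyrone-3-carboxylates with ynamines and ketene acetals. Bond formation is expected to be concerted but asynchronous, the bond from the alkyne CH to pyrone C6 leading, and gives the bridged lactone 21, which should lose CO2 by retro-[4+2] at the reaction temperature. Ring B is therefore closed by an intermolecular cycloaddition that makes C1'–C2' and C3'–C4' in one operation, and it emerges aromatic without elimination or oxidation. No stereocenter remains: the two bridgehead centers of 21 form as a racemate and are erased on aromatisation. The selectivity needed is regiochemical. The terminal alkyne carbon (largest HOMO coefficient, β to oxygen) should bond to C6 (largest LUMO coefficient, the vinylogous acceptor position of the C3 ester), so the oxygen-bearing carbon joins C3 and the aryloxy group ends up ortho to the ester. The unsubstituted alkyne terminus keeps attack at the methyl-bearing C6 sterically possible, and acetal, benzyl ether and aryl chloride are inert under neutral thermal conditions.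

Step 12
Reactants: 22 methyl 2-[2-(benzyloxy)-3-chloro-6-(1,3-dioxolan-2-yl)-4-methoxyphenoxy]-6-methoxy-4-methylbenzoate
Product: 23 methyl 2-[2-(benzyloxy)-3-chloro-6-formyl-4-methoxyphenoxy]-6-methoxy-4-methylbenzoate
Conditions: 1 M HCl, THF, rt
Reagents that add atoms: water, O
Why: Acid-catalysed acetal hydrolysis; the esters, aryl ethers and the benzyl ether should be stable to dilute acid at room temperature.

Step 13
Reactants: 23 methyl 2-[2-(benzyloxy)-3-chloro-6-formyl-4-methoxyphenoxy]-6-methoxy-4-methylbenzoate
Product: 24 3-(benzyloxy)-4-chloro-5-methoxy-2-[3-methoxy-2-(methoxycarbonyl)-5-methylphenoxy]benzoic acid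
Conditions: NaClO2, NaH2PO4, 2-methyl-2-butene, t-BuOH/THF/H2O, 0 °C → rt
Reagents that add atoms: sodium chlorite, [Na+].[O-]Cl=O
Why: Pinnick oxidation of the aryl aldehyde; the alkene scavenges hypochlorous acid, and because all phenols are still protected no ring chlorination is expected.

Step 14
Reactants: 24 3-(benzyloxy)-4-chloro-5-methoxy-2-[3-methoxy-2-(methoxycarbonyl)-5-methylphenoxy]benzoic acid
Product: 25 4-chloro-3-hydroxy-2-[3-hydroxy-2-(methoxycarbonyl)-5-methylphenoxy]-5-methoxybenzoic acid
Conditions: BCl3 (5 equiv), pentamethylbenzene, CH2Cl2, −78 → 0 °C; then H2O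
Reagents that add atoms: none
Why: Lewis-acid dealkylation; BCl3 cleaves the benzyl ether (the benzyl cation is trapped by pentamethylbenzene) and, through chelation to the ester carbonyl, the ortho methyl ether of ring B. The C5 methyl ether of ring A has no chelating neighbour and should survive at low temperature, as should the methyl ester and the aryl chloride.

Step 15
Reactants: 25 4-chloro-3-hydroxy-2-[3-hydroxy-2-(methoxycarbonyl)-5-methylphenoxy]-5-methoxybenzoic acid
Product: 26 2-(2-carboxy-3-hydroxy-5-methylphenoxy)-4-chloro-3-hydroxy-5-methoxybenzoic acid
Conditions: NaOH (2 M aq., excess), MeOH, 70 °C, argon; then 1 M HCl, 0 °C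
Reagents that add atoms: sodium hydroxide, [Na+].[OH-] (carboxyl oxygen)
Why: Saponification by acyl substitution; oxygen ortho substituents hinder far less than alkyl groups, and a depsidone-type lactone formed by attack of the C3 phenoxide on the ester would be opened by hydroxide to the same product. Cold acidification is used to avoid decarboxylation of the 2,6-dioxygenated acid.

## Compound list

1 | 2-chloro-1,3-dimethoxybenzene | COc1cccc(OC)c1Cl | starting material
2 | 3-chloro-2,4-dimethoxybenzaldehyde | O=Cc1ccc(OC)c(Cl)c1OC | intermediate
3 | 3-chloro-2-hydroxy-4-methoxybenzaldehyde | O=Cc1ccc(OC)c(Cl)c1O | intermediate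
4 | 2-(benzyloxy)-3-chloro-4-methoxybenzaldehyde | O=Cc1ccc(OC)c(Cl)c1OCc1ccccc1 | intermediate
5 | 2-(benzyloxy)-3-chloro-4-methoxyphenyl formate (not isolated) | O=COc1ccc(OC)c(Cl)c1OCc1ccccc1 | intermediate
6 | 2-(benzyloxy)-3-chloro-4-methoxyphenol | Oc1ccc(OC)c(Cl)c1OCc1ccccc1 | intermediate
7 | 2-(benzyloxy)-3-chloro-6-(hydroxymethyl)-4-methoxyphenol (not isolated) | OCc1cc(OC)c(Cl)c(OCc2ccccc2)c1O | intermediate
8 | 3-(benzyloxy)-4-chloro-2-hydroxy-5-methoxybenzaldehyde | O=Cc1cc(OC)c(Cl)c(OCc2ccccc2)c1O | intermediate
9 | trichloroethylene | ClC=C(Cl)Cl | starting material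
10 | dichloroacetylene (not isolated) | ClC#CCl | intermediate
11 | 3-(benzyloxy)-4-chloro-2-{[(E)-1,2-dichloroethenyl]oxy}-5-methoxybenzaldehyde | O=Cc1cc(OC)c(Cl)c(OCc2ccccc2)c1O/C(Cl)=C\Cl | intermediate
12 | 2-[3-(benzyloxy)-4-chloro-2-{[(E)-1,2-dichloroethenyl]oxy}-5-methoxyphenyl]-1,3-dioxolane | Cl\C=C(Cl)/Oc1c(C2OCCO2)cc(OC)c(Cl)c1OCc1ccccc1 | intermediate
13 | 2-{3-(benzyloxy)-4-chloro-2-[(chloroethynyl)oxy]-5-methoxyphenyl}-1,3-dioxolane (not isolated) | ClC#COc1c(C2OCCO2)cc(OC)c(Cl)c1OCc1ccccc1 | intermediate
14 | {[2-(benzyloxy)-3-chloro-6-(1,3-dioxolan-2-yl)-4-methoxyphenoxy]ethynyl}lithium (not isolated) | [Li]C#COc1c(C2OCCO2)cc(OC)c(Cl)c1OCc1ccccc1 | intermediate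
15 | 2-[3-(benzyloxy)-4-chloro-2-(ethynyloxy)-5-methoxyphenyl]-1,3-dioxolane | C#COc1c(C2OCCO2)cc(OC)c(Cl)c1OCc1ccccc1 | intermediate
16 | dimethyl malonate | COC(=O)CC(=O)OC | starting material
17 | diketene | C=C1CC(=O)O1 | starting material
18 | dimethyl 2-(3-oxobutanoyl)malonate (not isolated) | COC(=O)C(C(=O)OC)C(=O)CC(C)=O | intermediate
19 | methyl 4-hydroxy-6-methyl-2-oxo-2H-pyran-3-carboxylate | COC(=O)C1=C(O)C=C(C)OC1=O | intermediate
20 | methyl 4-methoxy-6-methyl-2-oxo-2H-pyran-3-carboxylate | COC(=O)C1=C(OC)C=C(C)OC1=O | intermediate
21 | methyl 5-[2-(benzyloxy)-3-chloro-6-(1,3-dioxolan-2-yl)-4-methoxyphenoxy]-8-methoxy-1-methyl-3-oxo-2-oxabicyclo[2.2.2]octa-5,7-diene-4-carboxylate (racemic, not isolated) | COC(=O)C12C(=O)OC(C)(C=C1OC)C=C2Oc3c(C4OCCO4)cc(OC)c(Cl)c3OCc5ccccc5 | intermediate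
22 | methyl 2-[2-(benzyloxy)-3-chloro-6-(1,3-dioxolan-2-yl)-4-methoxyphenoxy]-6-methoxy-4-methylbenzoate | COC(=O)c1c(OC)cc(C)cc1Oc1c(C2OCCO2)cc(OC)c(Cl)c1OCc1ccccc1 | intermediate
23 | methyl 2-[2-(benzyloxy)-3-chloro-6-formyl-4-methoxyphenoxy]-6-methoxy-4-methylbenzoate | COC(=O)c1c(OC)cc(C)cc1Oc1c(C=O)cc(OC)c(Cl)c1OCc1ccccc1 | intermediate
24 | 3-(benzyloxy)-4-chloro-5-methoxy-2-[3-methoxy-2-(methoxycarbonyl)-5-methylphenoxy]benzoic acid | COC(=O)c1c(OC)cc(C)cc1Oc1c(C(=O)O)cc(OC)c(Cl)c1OCc1ccccc1 | intermediate
25 | 4-chloro-3-hydroxy-2-[3-hydroxy-2-(methoxycarbonyl)-5-methylphenoxy]-5-methoxybenzoic acid | COC(=O)c1c(O)cc(C)cc1Oc1c(C(=O)O)cc(OC)c(Cl)c1O | intermediate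
26 | 2-(2-carboxy-3-hydroxy-5-methylphenoxy)-4-chloro-3-hydroxy-5-methoxybenzoic acid | COc1cc(C(=O)O)c(Oc2cc(C)cc(O)c2C(=O)O)c(O)c1Cl | target

## Step count and least certain steps

Total: 15 steps. Longest linear sequence: 13 steps (steps 1–8 and 11–15); the pyrone branch has 2 steps (9 and 10).

**Step 11 (key step).** The cycloaddition may be too slow, because the 4-methoxy group raises the LUMO of the pyrone and the 6-methyl group shields C6. Thermal oligomerisation of the terminal ynol ether, or polar addition of the alkyne at the methoxy-bearing C4 leading to [2+2]-type products, could then consume 15 before ring B forms. Fallback: the ring construction is given up and the C2–O–C2' bond is made by Ullmann etherification. Phenol 8 and the aryl bromide methyl 2-bromo-6-methoxy-4-methylbenzoate F1 (bought or prepared separately) are heated with CuI, picolinic acid and Cs2CO3 in DMSO at about 100 °C, the ortho ester of F1 assisting the copper insertion. The product is aldehyde 23, where the route is rejoined; steps 6–10 and 12 fall away.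

**Step 8.** The terminal aryl ethynyl ether may polymerise or hydrate during work-up and isolation, and excess n-BuLi may metalate the benzylic position. Fallback: setting out from 12, the lithium acetylide 14 is not protonated but silylated with Me3SiCl to the storable {[2-(benzyloxy)-3-chloro-6-(1,3-dioxolan-2-yl)-4-methoxyphenoxy]ethynyl}trimethylsilane F2, which is purified and kept. Immediately before step 11 it is desilylated with TBAF in THF at −78 °C, which returns to 15 as a solution that is never concentrated.

**Step 6.** O-vinylation may be sluggish because the phenoxide of 8 is delocalised into the aldehyde and flanked by two ortho substituents, so that decomposition of dichloroacetylene wins. Fallback: the order is reversed. Setting out from 8, the aldehyde is first acetalised (ethylene glycol, p-toluenesulfonic acid cat., benzene, Dean–Stark) to 2-(benzyloxy)-3-chloro-6-(1,3-dioxolan-2-yl)-4-methoxyphenol F3. Its non-conjugated and more nucleophilic potassium phenoxide (KH, THF) is then treated with 9 and gives 12 directly, where the route is rejoined.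

**Step 14.** The two cleavages may not keep pace. Incomplete demethylation next to the weakly chelating ester would call for warming, and warming risks loss of the C5 methyl ether and ring benzylation. Fallback: the two ethers are removed in separate operations of different mechanism. Setting out from 24, trifluoroacetic acid with pentamethylbenzene at room temperature should cleave only the benzyl ether and give 4-chloro-3-hydroxy-5-methoxy-2-[3-methoxy-2-(methoxycarbonyl)-5-methylphenoxy]benzoic acid F4. MgI2 (as its ether complex) in toluene at 80 °C should then remove only the methyl ether chelated to the ester carbonyl, by iodide attack on the methyl group, and return to 25.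

**Step 15.** The saponification may stall, because the substrate becomes a polyanion with a phenoxide ortho to the doubly ortho-substituted ester. The ring B acid may also decarboxylate if acidification is not kept cold. Fallback: the ester is cleaved before any phenol is set free. Setting out from 24, KOH in aqueous DMSO at 90 °C should give the diacid 3-(benzyloxy)-2-(2-carboxy-3-methoxy-5-methylphenoxy)-4-chloro-5-methoxybenzoic acid F5. BCl3 with pentamethylbenzene at −78 → 0 °C then removes the benzyl group and the methyl ether chelated to the ring B carboxyl, and returns to 26 under cold, non-basic conditions.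

## Further compounds

F1 | step 11 | methyl 2-bromo-6-methoxy-4-methylbenzoate | COC(=O)c1c(Br)cc(C)cc1OC
F2 | step 8 | {[2-(benzyloxy)-3-chloro-6-(1,3-dioxolan-2-yl)-4-methoxyphenoxy]ethynyl}trimethylsilane | C[Si](C)(C)C#COc1c(C2OCCO2)cc(OC)c(Cl)c1OCc1ccccc1
F3 | step 6 | 2-(benzyloxy)-3-chloro-6-(1,3-dioxolan-2-yl)-4-methoxyphenol | Oc1c(C2OCCO2)cc(OC)c(Cl)c1OCc1ccccc1
F4 | step 14 | 4-chloro-3-hydroxy-5-methoxy-2-[3-methoxy-2-(methoxycarbonyl)-5-methylphenoxy]benzoic acid | COC(=O)c1c(OC)cc(C)cc1Oc1c(C(=O)O)cc(OC)c(Cl)c1O
F5 | step 15 | 3-(benzyloxy)-2-(2-carboxy-3-methoxy-5-methylphenoxy)-4-chloro-5-methoxybenzoic acid | COc1cc(C)cc(Oc2c(C(=O)O)cc(OC)c(Cl)c2OCc2ccccc2)c1C(=O)O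
A1 | alternative 1 | methyl 3'-chloro-4,4'-dimethoxy-6-methyl-2',3-dioxo-3H-spiro[benzofuran-2,1'-cyclohex-3'-ene]-6'-carboxylate (racemic, ether oxygen and ester cis) | O=C1c2c(OC)cc(C)cc2O[C@@]13C(=O)C(Cl)=C(OC)C[C@@H]3C(=O)OC
A2 | alternative 1 | methyl (2Z)-2-(4-methoxy-6-methyl-3-oxo-1-benzofuran-2(3H)-ylidene)acetate | COC(=O)/C=C1\Oc2cc(C)cc(OC)c2C1=O
A3 | alternative 1 | [(2-chloro-1,3-dimethoxybuta-1,3-dien-1-yl)oxy]trimethylsilane | C=C(OC)C(Cl)=C(OC)O[Si](C)(C)C
A4 | alternative 2 | methyl trans-2-[2-(tert-butoxycarbonyl)-3-methoxy-5-methylphenoxy]-3,5-dioxocyclohexane-1-carboxylate (racemic) | COC(=O)[C@@H]1CC(=O)CC(=O)[C@H]1Oc1cc(C)cc(OC)c1C(=O)OC(C)(C)C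
A5 | alternative 2 | tert-butyl 2-methoxy-4-methyl-6-(2-oxopropoxy)benzoate | CC(=O)COc1cc(C)cc(OC)c1C(=O)OC(C)(C)C
A6 | alternative 2 | dimethyl fumarate | COC(=O)/C=C/C(=O)OC
A7 | alternative 3 | methyl 3-(benzyloxy)-4-chloro-2-[3-hydroxy-2-(methoxycarbonyl)-5-methylphenoxy]-5-methoxybenzoate | COC(=O)c1cc(OC)c(Cl)c(OCc2ccccc2)c1Oc1cc(C)cc(O)c1C(=O)OC
A8 | alternative 3 | methyl 3-(benzyloxy)-4-chloro-5-methoxy-2-[(3-methoxy-3-oxoprop-1-yn-1-yl)oxy]benzoate | COC(=O)C#COc1c(C(=O)OC)cc(OC)c(Cl)c1OCc1ccccc1
A9 | alternative 3 | [(1-methoxy-3-methylbuta-1,3-dien-1-yl)oxy]trimethylsilane | C=C(C)C=C(OC)O[Si](C)(C)C
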